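- The amounts came first: the flask held 10 mM of J, 15.0 mM of Z and 50.0 mM of L, so J was the limiting reagent, and I kept the books in fractions of the J charged.

| flask | J | Z | L | remark | time |
|---|---|---|---|---|---|
| amber | 14 mM | 15 mM | 50 mM | run made earlier |  |
| blue | 22 mM | 15 mM | 50 mM | run made earlier |  |
| teal | 10 mM | 30 mM | 50 mM | run made earlier |  |
| flask | 10 mM | 15.0 mM | 50.0 mM |  | 1.0 h |

| run | time / min | E / % | Q / % |
|---|---|---|---|
| amber | 20.0 | 11.5 | 15.4 |
| amber | 40.0 | 19.3 | 24.7 |
| amber | 50.0 | 22.6 | 28.0 |
| amber | 80.0 | 28.8 | 33.5 |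
| blue | 6.00 | 3.6 | 5.1 |
| blue | 12.0 | 7.0 | 9.4 |
| blue | 30.0 | 15.9 | 19.6 |
| blue | 80.0 | 30.5 | 32.2 |
| teal | 6.00 | 2.4 | 6.2 |
| teal | 12.0 | 4.5 | 12.2 |
| teal | 30.0 | 9.6 | 26.7 |
| teal | 80.0 | 16.9 | 44.2 |

(each reading ± 0.3 percentage points)

- reactions considered so far: J <-> G; Z + G -> Q; L + G -> E; 2 L -> D; Q <-> X

* ratio of E to Q at 80 s
* ratio of E to Q at 8.0 min
* ratio of E to Q at 1.0 h
* which of E and Q there is more of at 1.0 h

- Each J that reacted passed through G, and G met either Z, giving Q, or L, giving E. I divided the rate of E by the rate at which Q was made, so time and G dropped out: E made per Q made is a constant times L over Z. The Q that stood was less than the Q made, by what had passed on to X.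
- In amber at 20.0 min, the reading of E over Q, times Z over L, gave 0.224. This split, E made per Q made with L and Z equal, is the selectivity factor. Teal, with twice the Z, gave 0.221 at 12.0 min.
- First entry: with the flask's charges the split gave a ratio of 0.747, so I put 57.2% of the J standing as E or Q down to Q.
- Second entry: E plus Q stood at 62.3% in amber, 62.7% in blue and 61.1% in teal at 80.0 min, close together although the charges differed. So I read the flask's total off amber, between 50.0 min and 80.0 min: 54.5% at 1.0 h.
- Closing the books at 1.0 h: Q 31.2%, E 23.3%, and 45.5% for J, G and X together.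
- Those entries cost Z 20.8% of its own charge and L 4.66% of its own. Leaving X aside and taking half of each as the mean over the run, I reckoned 0.814 at 1.0 h and kept 0.747 for 80 s and 8.0 min, with Q ahead.
- The forecast gave 0.7, 0.715 and 0.78, with Q ahead, noting “The ratio drifts upward as Z is consumed, faster at high J.” My last figure stood higher than its own.

The flask gave 0.732, 0.731 and 0.769, with Q at 31.3% and E at 24.0%.

    J ⇌ G (K = 0.0540, k = 1.00 h⁻¹)
    Z + G → Q (k = 15000 M⁻¹ h⁻¹)
    L + G → E (k = 3300 M⁻¹ h⁻¹)
    2 L → D (k = 6.30 M⁻¹ h⁻¹)
    Q ⇌ X (K = 25.0, k = 0.300 h⁻¹)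

At 1.0 h the flask held 75.4% of its Z and 58.4% of its L, though E accounts for 4.81% of the L charge. The ratio stood at 0.769 because of the consumption of L together with the time allowed: with L held the flask ended at 0.985, and at 10.0 h the ratio was 5.51. The step pairing L into D is a part of that consumption: without it the flask ended at 0.959. With 38 mM of Z, the split predicts 0.295, and that neighbour flask gave 0.290.

Readings and results are calculated for substances that don't exist.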